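Ring A of the isoflavone is disconnected across C8–C7, C6–C5 and C5–C4a. A Dötz benzannulation of a 5-aryl-4-pyranon-2-yl(methoxy)carbene complex of zerovalent chromium with a terminal alkyne and one CO ligand builds ring A in one operation. It exploits the para-dioxygenated, pentasubstituted ring A (O at C5 and C8, side chain at C6, H at C7) fused to the pyranone at C4a–C8a: O5 (from CO) and O8 (from the carbene) arrive differentiated and the chain lands at C6. The precursor is the pentacarbonylchromium carbene carrying the complete, MOM-protected ring B; its partner is the triethylsilyl ether of 2-methylhex-5-yn-2-ol.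

Key step: step 11

Remark: positions are numbered as in 4H-chromen-4-one; the target has no stereocentre; compound 1, the 2-methylprop-1-enyl Grignard solution and C8K are taken as purchased.

Step 1
Reactants: 1 5-bromo-2,4-dihydroxybenzaldehyde
Product: 2 5-bromo-2-hydroxy-4-(methoxymethoxy)benzaldehyde
Conditions: MOMCl, K2CO3, acetone, 0 °C → rt
Reagents that add atoms: chloromethyl methyl ether, COCCl
Why: Base-mediated O-alkylation (acetal formation) should occur at the more acidic, unchelated 4-hydroxyl, because the 2-hydroxyl is held in a hydrogen bond to the aldehyde.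

Step 2
Reactants: 2 5-bromo-2-hydroxy-4-(methoxymethoxy)benzaldehyde
Product: 4 6-bromo-7-(methoxymethoxy)-2,2-dimethyl-2H-chromene, via allylic diol 3 (not isolated)
Conditions: Me2C=CHMgBr (2.4 equiv), THF, 0 °C → rt; H2O quench; crude 3, PPTS (cat.), PhMe, 60 °C
Reagents that add atoms: 2-methylprop-1-enylmagnesium bromide, CC(C)=C[Mg]Br
Why: Grignard addition to the aldehyde (the first equivalent is consumed by the phenol) gives the o-hydroxybenzyl allylic alcohol 3, which on mild acid should lose water to an o-quinone methide that closes by oxa-6π-electrocyclisation to the 2,2-dimethyl-2H-chromene; the pyran ring can only fuse at the former formyl carbon, so bromine ends at C6 next to the protected oxygen at C7.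

Step 3
Reactants: 4 6-bromo-7-(methoxymethoxy)-2,2-dimethyl-2H-chromene
Product: 6 2-[7-(methoxymethoxy)-2,2-dimethyl-2H-chromen-6-yl]-4,4,5,5-tetramethyl-1,3,2-dioxaborolane, via aryllithium 5 (not isolated)
Conditions: n-BuLi, THF, −78 °C; iPrOBpin, −78 °C → rt; H2O
Reagents that add atoms: 2-isopropoxy-4,4,5,5-tetramethyl-1,3,2-dioxaborolane, CC(C)OB1OC(C)(C)C(C)(C)O1
Why: Bromine–lithium exchange is fast at low temperature and the ortho acetal oxygen stabilises aryllithium 5, which is trapped by the borate ester (lithiation–borylation).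

Step 4
Reactants: 7 kojic acid
Product: 8 6-(hydroxymethyl)-4-oxo-4H-pyran-3-yl trifluoromethanesulfonate
Conditions: PhNTf2, Et3N, DMF, 0 °C → rt
Reagents that add atoms: N-phenylbis(trifluoromethanesulfonimide), O=S(=O)(N(c1ccccc1)S(=O)(=O)C(F)(F)F)C(F)(F)F
Why: The acidic enolic 5-hydroxyl should be triflated as its ammonium salt, whereas the neutral primary alcohol does not react with this mild sulfonyl-transfer reagent (chemoselective O-sulfonylation).

Step 5
Reactants: 8 6-(hydroxymethyl)-4-oxo-4H-pyran-3-yl trifluoromethanesulfonate; 6 2-[7-(methoxymethoxy)-2,2-dimethyl-2H-chromen-6-yl]-4,4,5,5-tetramethyl-1,3,2-dioxaborolane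
Product: 9 2-(hydroxymethyl)-5-[7-(methoxymethoxy)-2,2-dimethyl-2H-chromen-6-yl]-4H-pyran-4-one
Conditions: Pd(dppf)Cl2 (5 mol %), K3PO4, 1,4-dioxane/H2O, 70 °C
Reagents that add atoms: none
Why: Suzuki–Miyaura coupling of the enol triflate of an α-oxygenated enone with the aryl boronate; oxidative addition into the electron-poor C–OTf bond is easy and the free hydroxymethyl group is tolerated.

Step 6
Reactants: 9 2-(hydroxymethyl)-5-[7-(methoxymethoxy)-2,2-dimethyl-2H-chromen-6-yl]-4H-pyran-4-one
Product: 10 5-[7-(methoxymethoxy)-2,2-dimethyl-2H-chromen-6-yl]-4-oxo-4H-pyran-2-carboxylic acid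
Conditions: TEMPO (cat.), PhI(OAc)2, MeCN/H2O, rt
Reagents that add atoms: water, O
Why: Oxoammonium-mediated oxidation of the primary alcohol in aqueous acetonitrile runs through the readily hydrated, electron-poor aldehyde to the acid under near-neutral conditions that should leave the acetal, the chromene alkene and the pyranone untouched.

Step 7
Reactants: 10 5-[7-(methoxymethoxy)-2,2-dimethyl-2H-chromen-6-yl]-4-oxo-4H-pyran-2-carboxylic acid
Product: 11 5-[7-(methoxymethoxy)-2,2-dimethyl-2H-chromen-6-yl]-4-oxo-4H-pyran-2-carbonyl chloride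
Conditions: Me2C=C(Cl)NMe2, CH2Cl2, 0 °C → rt; evaporate, pentane wash
Reagents that add atoms: 1-chloro-N,N,2-trimethylprop-1-en-1-amine, CC(C)=C(Cl)N(C)C
Why: The α-chloroenamine converts the acid into the acid chloride under neutral conditions, giving only an amide by-product and no HCl that could cleave the MOM acetal.

Step 8
Reactants: 11 5-[7-(methoxymethoxy)-2,2-dimethyl-2H-chromen-6-yl]-4-oxo-4H-pyran-2-carbonyl chloride; 12 hexacarbonylchromium
Product: 15 pentacarbonyl{methoxy[5-(7-(methoxymethoxy)-2,2-dimethyl-2H-chromen-6-yl)-4-oxo-4H-pyran-2-yl]methylidene}chromium, via K2Cr(CO)5 13 (not isolated), via potassium acylchromate 14 (not isolated)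
Conditions: Cr(CO)6, C8K (2 equiv), THF, −78 → 0 °C; 11, −78 → 0 °C; MeOTf, −78 → 0 °C
Reagents that add atoms: methyl trifluoromethanesulfonate, COS(=O)(=O)C(F)(F)F
Why: Acylation of the strongly nucleophilic pentacarbonylchromate dianion by the acid chloride gives acylchromate 14, whose anionic oxygen is O-methylated by the hard electrophile MeOTf (the known route from acid chlorides to alkoxycarbene complexes); addition at −78 °C should keep the dianion away from the pyranone enone.

Step 9
Reactants: 16 ethyl pent-4-ynoate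
Product: 17 2-methylhex-5-yn-2-ol
Conditions: MeMgBr (3.2 equiv), THF, 0 °C → rt; H2O
Reagents that add atoms: methylmagnesium bromide, C[Mg]Br
Why: Double Grignard addition to the ester gives the tertiary alcohol; the extra equivalent covers deprotonation of the terminal alkyne, which is restored on quench.

Step 10
Reactants: 17 2-methylhex-5-yn-2-ol
Product: 18 triethyl[(2-methylhex-5-yn-2-yl)oxy]silane
Conditions: TESOTf, 2,6-lutidine, CH2Cl2, −78 → 0 °C
Reagents that add atoms: triethylsilyl trifluoromethanesulfonate, CC[Si](CC)(CC)OS(=O)(=O)C(F)(F)F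
Why: A silyl triflate with a hindered pyridine base silylates the tertiary alcohol (O-silylation), masking a hydroxyl that could otherwise trap the ketene intermediate of step 11 as a lactone.

Step 11
Reactants: 15 pentacarbonyl{methoxy[5-(7-(methoxymethoxy)-2,2-dimethyl-2H-chromen-6-yl)-4-oxo-4H-pyran-2-yl]methylidene}chromium; 18 triethyl[(2-methylhex-5-yn-2-yl)oxy]silane
Product: 20 5-hydroxy-8-methoxy-3-[7-(methoxymethoxy)-2,2-dimethyl-2H-chromen-6-yl]-6-[3-methyl-3-(triethylsilyloxy)butyl]-4H-chromen-4-one, via tricarbonylchromium arene complex 19 (not isolated)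
Conditions: 18 (2 equiv), THF (0.05 M), 55 °C, Ar; then air, Et2O, rt
Reagents that add atoms: none
Why: Thermal loss of one CO from 15 lets 18 coordinate and insert into the Cr=C bond to give an η3-vinylcarbene, CO insertion gives a chromium-bound dienylketene whose ketene carbon closes onto pyranone C3 (future C4a), and enolisation of the resulting dienone gives the 4-methoxyphenol as its Cr(CO)3 complex 19, which air should release. This is the Dötz benzannulation of alkenyl- and heteroaryl(alkoxy)carbene complexes of zerovalent chromium with terminal alkynes, the closest relatives being the 2-furyl and dihydropyranyl carbenes. Ring A is closed by a 6π-electrocyclisation (bond C5–C4a) after C8–C7 and C6–C5 have been made by the two insertions, and no stereocentre is formed. The step needs regioselective alkyne insertion and phenol formation in preference to furan, cyclobutenone or CO-free five-ring products. The first is secured by the terminal alkyne, whose substituted carbon ends next to the CO-derived carbon for steric reasons (chain at C6, H at C7); the second by the alkenyl-type carbene with a free C3–H terminus, the coordinating solvent and moderate dilution. The C4a proton of the dienone lies between two carbonyl groups, so tautomerisation should be fast, leaving the ketene oxygen as the chelated 5-OH and the carbene oxygen as 8-OMe.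

Step 12
Reactants: 20 5-hydroxy-8-methoxy-3-[7-(methoxymethoxy)-2,2-dimethyl-2H-chromen-6-yl]-6-[3-methyl-3-(triethylsilyloxy)butyl]-4H-chromen-4-one
Product: 21 3-[7-(methoxymethoxy)-2,2-dimethyl-2H-chromen-6-yl]-6-[3-methyl-3-(triethylsilyloxy)butyl]-4H-chromene-4,5,8-trione
Conditions: PhI(OAc)2 (1.1 equiv), MeCN/H2O (4:1), 0 °C
Reagents that add atoms: water, O
Why: The trivalent iodine reagent oxidises the p-methoxyphenol to a cationic intermediate that is captured by water at C8 and loses methanol (oxidative demethylation to the p-quinone); the non-phenolic ring B should not be attacked under these mild conditions.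

Step 13
Reactants: 21 3-[7-(methoxymethoxy)-2,2-dimethyl-2H-chromen-6-yl]-6-[3-methyl-3-(triethylsilyloxy)butyl]-4H-chromene-4,5,8-trione
Product: 23 target, via protected hydroquinone 22 (not isolated)
Conditions: Na2S2O4, EtOAc/H2O, rt, Ar; organic phase concentrated; then 2 M HCl, MeOH/THF, 40 °C, Ar
Reagents that add atoms: none
Why: Dithionite reduces the quinone to the hydroquinone, and acid-catalysed methanolysis then cleaves the MOM acetal at its acetal carbon and the silyl ether at silicon, so the tertiary C–O bond is never ionised; exclusion of air protects the hydroquinone.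

Compound list
1 | 5-bromo-2,4-dihydroxybenzaldehyde | O=Cc1cc(Br)c(O)cc1O | starting material
2 | 5-bromo-2-hydroxy-4-(methoxymethoxy)benzaldehyde | COCOc1cc(O)c(C=O)cc1Br | intermediate
3 | 4-bromo-2-(1-hydroxy-3-methylbut-2-en-1-yl)-5-(methoxymethoxy)phenol (racemic) | COCOc1cc(O)c(C(O)C=C(C)C)cc1Br | intermediate (not isolated)
4 | 6-bromo-7-(methoxymethoxy)-2,2-dimethyl-2H-chromene | COCOc1cc2OC(C)(C)C=Cc2cc1Br | intermediate
5 | [7-(methoxymethoxy)-2,2-dimethyl-2H-chromen-6-yl]lithium | COCOc1cc2OC(C)(C)C=Cc2cc1[Li] | intermediate (not isolated)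
6 | 2-[7-(methoxymethoxy)-2,2-dimethyl-2H-chromen-6-yl]-4,4,5,5-tetramethyl-1,3,2-dioxaborolane | COCOc1cc2OC(C)(C)C=Cc2cc1B1OC(C)(C)C(C)(C)O1 | intermediate
7 | kojic acid, 5-hydroxy-2-(hydroxymethyl)-4H-pyran-4-one | OCc1cc(=O)c(O)co1 | starting material
8 | 6-(hydroxymethyl)-4-oxo-4H-pyran-3-yl trifluoromethanesulfonate | OCc1cc(=O)c(OS(=O)(=O)C(F)(F)F)co1 | intermediate
9 | 2-(hydroxymethyl)-5-[7-(methoxymethoxy)-2,2-dimethyl-2H-chromen-6-yl]-4H-pyran-4-one | OCc1cc(=O)c(-c2cc3C=CC(C)(C)Oc3cc2OCOC)co1 | intermediate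
10 | 5-[7-(methoxymethoxy)-2,2-dimethyl-2H-chromen-6-yl]-4-oxo-4H-pyran-2-carboxylic acid | OC(=O)c1cc(=O)c(-c2cc3C=CC(C)(C)Oc3cc2OCOC)co1 | intermediate
11 | 5-[7-(methoxymethoxy)-2,2-dimethyl-2H-chromen-6-yl]-4-oxo-4H-pyran-2-carbonyl chloride | ClC(=O)c1cc(=O)c(-c2cc3C=CC(C)(C)Oc3cc2OCOC)co1 | intermediate
12 | hexacarbonylchromium, Cr(CO)6 | O=C=[Cr](=C=O)(=C=O)(=C=O)(=C=O)=C=O | starting material
13 | dipotassium pentacarbonylchromate, K2Cr(CO)5 | [K+].[K+].O=C=[Cr-2](=C=O)(=C=O)(=C=O)=C=O | intermediate (not isolated)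
14 | potassium acylpentacarbonylchromate from 11, K[(CO)5Cr–C(O)R] | [K+].[O-]C(=[Cr](=C=O)(=C=O)(=C=O)(=C=O)=C=O)c1cc(=O)c(-c2cc3C=CC(C)(C)Oc3cc2OCOC)co1 | intermediate (not isolated)
15 | pentacarbonyl{methoxy[5-(7-(methoxymethoxy)-2,2-dimethyl-2H-chromen-6-yl)-4-oxo-4H-pyran-2-yl]methylidene}chromium | COC(=[Cr](=C=O)(=C=O)(=C=O)(=C=O)=C=O)c1cc(=O)c(-c2cc3C=CC(C)(C)Oc3cc2OCOC)co1 | intermediate
16 | ethyl pent-4-ynoate | CCOC(=O)CCC#C | starting material
17 | 2-methylhex-5-yn-2-ol | C#CCCC(C)(C)O | intermediate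
18 | triethyl[(2-methylhex-5-yn-2-yl)oxy]silane | C#CCCC(C)(C)O[Si](CC)(CC)CC | intermediate
19 | tricarbonylchromium complex of 20, Cr(CO)3 bound η6 to ring A (written as two parts) | COc1cc(CCC(C)(C)O[Si](CC)(CC)CC)c(O)c2c1occ(-c1cc3C=CC(C)(C)Oc3cc1OCOC)c2=O.O=C=[Cr](=C=O)=C=O | intermediate (not isolated)
20 | 5-hydroxy-8-methoxy-3-[7-(methoxymethoxy)-2,2-dimethyl-2H-chromen-6-yl]-6-[3-methyl-3-(triethylsilyloxy)butyl]-4H-chromen-4-one | COc1cc(CCC(C)(C)O[Si](CC)(CC)CC)c(O)c2c1occ(-c1cc3C=CC(C)(C)Oc3cc1OCOC)c2=O | intermediate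
21 | 3-[7-(methoxymethoxy)-2,2-dimethyl-2H-chromen-6-yl]-6-[3-methyl-3-(triethylsilyloxy)butyl]-4H-chromene-4,5,8-trione | O=C1C=C(CCC(C)(C)O[Si](CC)(CC)CC)C(=O)C2=C1OC=C(c1cc3C=CC(C)(C)Oc3cc1OCOC)C2=O | intermediate
22 | 5,8-dihydroxy-3-[7-(methoxymethoxy)-2,2-dimethyl-2H-chromen-6-yl]-6-[3-methyl-3-(triethylsilyloxy)butyl]-4H-chromen-4-one | Oc1cc(CCC(C)(C)O[Si](CC)(CC)CC)c(O)c2c1occ(-c1cc3C=CC(C)(C)Oc3cc1OCOC)c2=O | intermediate (not isolated)
23 | 5,8-dihydroxy-6-(3-hydroxy-3-methylbutyl)-3-(7-hydroxy-2,2-dimethyl-2H-chromen-6-yl)-4H-chromen-4-one | CC(C)(O)CCc1cc(O)c2occ(-c3cc4c(cc3O)OC(C)(C)C=C4)c(=O)c2c1O | target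

Total step count: 13.
Longest linear sequence: 10 steps (steps 1, 2, 3, 5, 6, 7, 8, 11, 12, 13).

Steps most likely to fail

1. Step 11. After alkyne and CO insertion the dienylketene may not close onto the electron-poor C3 terminus and may drain into cyclobutenone, furan or CO-free five-ring products, or a second alkyne may insert. The fallback builds ring A without chromium; it sets out from boronate 6 and comes back at 20.
- Purchased 2,5-dimethoxyphenol F1 adds to tert-butyl propiolate (DABCO cat.) to give tert-butyl (E)-3-(2,5-dimethoxyphenoxy)prop-2-enoate F2.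
- P2O5/MeSO3H cleaves the ester and closes the acid by Friedel–Crafts acylation at the only free ortho position, giving 5,8-dimethoxy-4H-chromen-4-one F3.
- Piperidine opens the pyranone to (E)-1-(2-hydroxy-3,6-dimethoxyphenyl)-3-(piperidin-1-yl)prop-2-en-1-one F4, and I2 recloses it to 3-iodo-5,8-dimethoxy-4H-chromen-4-one F5.
- BCl3 cleaves only the methyl ether peri to the carbonyl, giving 5-hydroxy-3-iodo-8-methoxy-4H-chromen-4-one F6, and NBS brominates ortho to the phenol to give 6-bromo-5-hydroxy-3-iodo-8-methoxy-4H-chromen-4-one F7.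
- Suzuki–Miyaura coupling with 6 at the more reactive C3–I bond gives 6-bromo-5-hydroxy-8-methoxy-3-[7-(methoxymethoxy)-2,2-dimethyl-2H-chromen-6-yl]-4H-chromen-4-one F8.
- 2-Methylbut-3-en-2-ol is silylated (TESOTf) to triethyl[(2-methylbut-3-en-2-yl)oxy]silane F9 and hydroborated with 9-BBN to 9-[3-methyl-3-(triethylsilyloxy)butyl]-9-borabicyclo[3.3.1]nonane F10; B-alkyl Suzuki coupling of F10 with F8 (Pd(dppf)Cl2, K3PO4) gives 20.

2. Step 8. The strongly reducing, nucleophilic chromate dianion may transfer an electron to the 5-aryl-pyranone, or add to its C6, instead of attacking the acid chloride; methylation may also stray to the pyranone carbonyl. The fallback runs the chromium chemistry before ring B is attached, on a pyranone whose C5 oxygen donor makes C6 less electrophilic. It sets out from 13 (made from 12 as in step 8), uses 18 and 6, and comes back at 20.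
- Purchased 5-(benzyloxy)-4-oxo-4H-pyran-2-carboxylic acid F11 is converted with 1-chloro-N,N,2-trimethylprop-1-en-1-amine into 5-(benzyloxy)-4-oxo-4H-pyran-2-carbonyl chloride F12.
- F12 with 13 gives the potassium acylchromate F13, and MeOTf gives pentacarbonyl{[5-(benzyloxy)-4-oxo-4H-pyran-2-yl](methoxy)methylidene}chromium F14.
- Benzannulation with 18 under the conditions of step 11 gives 3-(benzyloxy)-5-hydroxy-8-methoxy-6-[3-methyl-3-(triethylsilyloxy)butyl]-4H-chromen-4-one F15.
- Hydrogenolysis (H2, Pd/C) gives 3,5-dihydroxy-8-methoxy-6-[3-methyl-3-(triethylsilyloxy)butyl]-4H-chromen-4-one F16.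
- PhNTf2 triflates only the 3-hydroxyl, the 5-hydroxyl being held in the stronger hydrogen bond, to give 5-hydroxy-8-methoxy-6-[3-methyl-3-(triethylsilyloxy)butyl]-4-oxo-4H-chromen-3-yl trifluoromethanesulfonate F17; Suzuki–Miyaura coupling with 6 gives 20.

3. Step 12. Oxidation by the trivalent iodine reagent may be slow at the chelated 5-hydroxyl and spill over to the electron-rich ring B or its chromene double bond, and the quinone may add water or acetate at C7. The fallback avoids the redox detour by putting a non-oxidatively removable group on O8; it sets out from acylchromate 14 and comes back at 22.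
- 14 is acylated with acetyl bromide at −40 °C to the acetoxycarbene complex F18, and allyl alcohol displaces acetate to give the allyloxycarbene complex F19 (the known acylation–alcoholysis route to alkoxycarbene complexes).
- Benzannulation with 18 as in step 11 gives 8-(allyloxy)-5-hydroxy-3-[7-(methoxymethoxy)-2,2-dimethyl-2H-chromen-6-yl]-6-[3-methyl-3-(triethylsilyloxy)butyl]-4H-chromen-4-one F20.
- Zerovalent palladium (Pd(PPh3)4) with morpholine transfers the allyl group to the amine and gives hydroquinone 22, which goes into the acid treatment of step 13.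

Further compounds
F1 | step 11 | 2,5-dimethoxyphenol (purchased) | COc1ccc(OC)c(O)c1
F2 | step 11 | tert-butyl (E)-3-(2,5-dimethoxyphenoxy)prop-2-enoate | COc1ccc(OC)c(O/C=C/C(=O)OC(C)(C)C)c1
F3 | step 11 | 5,8-dimethoxy-4H-chromen-4-one | COc1ccc(OC)c2occc(=O)c12
F4 | step 11 | (E)-1-(2-hydroxy-3,6-dimethoxyphenyl)-3-(piperidin-1-yl)prop-2-en-1-one | COc1ccc(OC)c(C(=O)/C=C/N2CCCCC2)c1O
F5 | step 11 | 3-iodo-5,8-dimethoxy-4H-chromen-4-one | COc1ccc(OC)c2occ(I)c(=O)c12
F6 | step 11 | 5-hydroxy-3-iodo-8-methoxy-4H-chromen-4-one | COc1ccc(O)c2c1occ(I)c2=O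
F7 | step 11 | 6-bromo-5-hydroxy-3-iodo-8-methoxy-4H-chromen-4-one | COc1cc(Br)c(O)c2c1occ(I)c2=O
F8 | step 11 | 6-bromo-5-hydroxy-8-methoxy-3-[7-(methoxymethoxy)-2,2-dimethyl-2H-chromen-6-yl]-4H-chromen-4-one | COc1cc(Br)c(O)c2c1occ(-c1cc3C=CC(C)(C)Oc3cc1OCOC)c2=O
F9 | step 11 | triethyl[(2-methylbut-3-en-2-yl)oxy]silane | C=CC(C)(C)O[Si](CC)(CC)CC
F10 | step 11 | 9-[3-methyl-3-(triethylsilyloxy)butyl]-9-borabicyclo[3.3.1]nonane | CC[Si](CC)(CC)OC(C)(C)CCB1C2CCCC1CCC2
F11 | step 8 | 5-(benzyloxy)-4-oxo-4H-pyran-2-carboxylic acid (purchased) | OC(=O)c1cc(=O)c(OCc2ccccc2)co1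
F12 | step 8 | 5-(benzyloxy)-4-oxo-4H-pyran-2-carbonyl chloride | ClC(=O)c1cc(=O)c(OCc2ccccc2)co1
F13 | step 8 | potassium acylpentacarbonylchromate from F12 | [K+].[O-]C(=[Cr](=C=O)(=C=O)(=C=O)(=C=O)=C=O)c1cc(=O)c(OCc2ccccc2)co1
F14 | step 8 | pentacarbonyl{[5-(benzyloxy)-4-oxo-4H-pyran-2-yl](methoxy)methylidene}chromium | COC(=[Cr](=C=O)(=C=O)(=C=O)(=C=O)=C=O)c1cc(=O)c(OCc2ccccc2)co1
F15 | step 8 | 3-(benzyloxy)-5-hydroxy-8-methoxy-6-[3-methyl-3-(triethylsilyloxy)butyl]-4H-chromen-4-one | COc1cc(CCC(C)(C)O[Si](CC)(CC)CC)c(O)c2c1occ(OCc1ccccc1)c2=O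
F16 | step 8 | 3,5-dihydroxy-8-methoxy-6-[3-methyl-3-(triethylsilyloxy)butyl]-4H-chromen-4-one | COc1cc(CCC(C)(C)O[Si](CC)(CC)CC)c(O)c2c1occ(O)c2=O
F17 | step 8 | 5-hydroxy-8-methoxy-6-[3-methyl-3-(triethylsilyloxy)butyl]-4-oxo-4H-chromen-3-yl trifluoromethanesulfonate | COc1cc(CCC(C)(C)O[Si](CC)(CC)CC)c(O)c2c1occ(OS(=O)(=O)C(F)(F)F)c2=O
F18 | step 12 | pentacarbonyl{acetoxy[5-(7-(methoxymethoxy)-2,2-dimethyl-2H-chromen-6-yl)-4-oxo-4H-pyran-2-yl]methylidene}chromium | CC(=O)OC(=[Cr](=C=O)(=C=O)(=C=O)(=C=O)=C=O)c1cc(=O)c(-c2cc3C=CC(C)(C)Oc3cc2OCOC)co1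
F19 | step 12 | pentacarbonyl{(allyloxy)[5-(7-(methoxymethoxy)-2,2-dimethyl-2H-chromen-6-yl)-4-oxo-4H-pyran-2-yl]methylidene}chromium | C=CCOC(=[Cr](=C=O)(=C=O)(=C=O)(=C=O)=C=O)c1cc(=O)c(-c2cc3C=CC(C)(C)Oc3cc2OCOC)co1
F20 | step 12 | 8-(allyloxy)-5-hydroxy-3-[7-(methoxymethoxy)-2,2-dimethyl-2H-chromen-6-yl]-6-[3-methyl-3-(triethylsilyloxy)butyl]-4H-chromen-4-one | C=CCOc1cc(CCC(C)(C)O[Si](CC)(CC)CC)c(O)c2c1occ(-c1cc3C=CC(C)(C)Oc3cc1OCOC)c2=O
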